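The disconnection on which everything rests is the cut of C6–C7 and C7–C8 in ring B: the C6 carbonyl flanked by isopropyl-bearing C7 is the retron of a one-carbon ring expansion. In one operation, Sc(OTf)3-catalysed insertion of 2-methyl-1-diazopropane into (R)-3-methyl-3-[4-(4-methoxybenzyloxymethyl)pent-4-enyl]cyclopentanone enlarges the five-membered ring to ring B and installs the secondary isopropyl group next to the carbonyl. The precursor holds only the quaternary C10, set by one asymmetric conjugate addition, and a masked C4 ketone. Ring A is closed afterwards by aldol reaction (C4–C5). Because that closure should favour the 4β-alcohol, C4 is re-set at the end by α-face dihydroxylation of the 4(15)-alkene.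

Key step: step 7

Remark: eudesmane numbering (C1–C15) and α/β descriptors (C10 methyl = β; 5αH = trans ring fusion; 7αH = 7β-isopropyl) are used throughout; in step 5 the ligand antipode that gives the (R) ketone is taken, its sense of induction being assumed by analogy with six-membered enones.

Step 1
Reactants: 1 2,3-dibromoprop-1-ene; 2 (4-methoxyphenyl)methanol
Product: 3 2-bromoallyl 4-methoxybenzyl ether
Conditions: NaH, THF, 0 °C → rt
Reagents that add atoms: none
Why: Williamson ether synthesis, in which the alkoxide of 2 displaces the allylic bromide of 1 (SN2) while the vinylic bromide stays inert.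

Step 2
Reactants: 4 allyl tert-butyldimethylsilyl ether; 3 2-bromoallyl 4-methoxybenzyl ether
Product: 6 tert-butyldimethylsilyl ether of 4-[(4-methoxybenzyloxy)methyl]pent-4-en-1-ol, via alkylborane 5 (not isolated)
Conditions: 9-BBN-H, THF, rt; then 3, Pd(dppf)Cl2 (5 mol%), K3PO4 (aq), DMF, 50 °C
Reagents that add atoms: none
Why: Anti-Markovnikov hydroboration of 4 followed by B-alkyl Suzuki–Miyaura coupling with the vinyl bromide should join C3 to C4 without touching the allylic ether.

Step 3
Reactants: 6 tert-butyldimethylsilyl ether of 4-[(4-methoxybenzyloxy)methyl]pent-4-en-1-ol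
Product: 7 4-[(4-methoxybenzyloxy)methyl]pent-4-en-1-ol
Conditions: Bu4NF, THF, 0 °C → rt
Reagents that add atoms: none
Why: Fluoride-mediated desilylation of a primary silyl ether, to which the 4-methoxybenzyl ether and the alkene are inert.

Step 4
Reactants: 7 4-[(4-methoxybenzyloxy)methyl]pent-4-en-1-ol
Product: 8 5-bromo-2-[(4-methoxybenzyloxy)methyl]pent-1-ene
Conditions: CBr4, PPh3, CH2Cl2, 0 °C
Reagents that add atoms: carbon tetrabromide, BrC(Br)(Br)Br
Why: Appel bromination of the primary alcohol under neutral conditions that should spare the acid-sensitive allylic 4-methoxybenzyl ether.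

Step 5
Reactants: 8 5-bromo-2-[(4-methoxybenzyloxy)methyl]pent-1-ene; 9 3-methylcyclopent-2-en-1-one
Product: 11 (R)-3-methyl-3-[4-(4-methoxybenzyloxymethyl)pent-4-enyl]cyclopentanone, via Grignard reagent 10 (not isolated)
Conditions: Mg, Et2O, rt; then 9, Cu(OTf)2 (3 mol%), leucinol-derived 1-(1-hydroxy-4-methylpentan-2-yl)-3-mesityl-4,5-dihydroimidazolium hexafluorophosphate (4 mol%), Et2O, 0 °C
Reagents that add atoms: none
Why: Copper-catalysed asymmetric conjugate addition of a Grignard reagent to a β-substituted cyclic enone, in which the carbene-bound alkylcopper species adds to one enantiotopic face of 9 and so sets the quaternary C10 as (R).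

Step 6
Reactants: 12 2-methylpropanal
Product: 13 (2-methylpropylidene)hydrazine
Conditions: N2H4·H2O (excess), EtOH, 0 °C → rt; used fresh
Reagents that add atoms: hydrazine (as hydrate), NN
Why: Condensation of the aldehyde with hydrazine gives the hydrazone, the excess of hydrazine suppressing azine formation.

Step 7
Reactants: 11 (R)-3-methyl-3-[4-(4-methoxybenzyloxymethyl)pent-4-enyl]cyclopentanone; 13 (2-methylpropylidene)hydrazine
Product: 15 (5R)-2-isopropyl-5-methyl-5-[4-(4-methoxybenzyloxymethyl)pent-4-enyl]cyclohexanone (both C7 epimers), via 2-methyl-1-diazopropane 14 (not isolated)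
Conditions: 13, (COCl)2, DMSO, Et3N, THF, −78 °C, cold filtration; then 11, Sc(OTf)3 (10 mol%), toluene, −78 → −20 °C
Reagents that add atoms: none
Why: Sc(OTf)3 binds the C6 carbonyl of 11, the nucleophilic diazo carbon of 14 (the future C7) adds to C6, and in the resulting diazonium alkoxide C8 shifts from C6 to C7 antiperiplanar to the departing N2, which forms C6–C7 and C7–C8. The closest known reaction type is the Sc(OTf)3-catalysed homologation of cycloalkanones with monosubstituted diazoalkanes, a Tiffeneau–Demjanov-type ring expansion. Ring B is not made by a cyclisation but by enlargement of the five-membered ring through this 1,2-shift. The new stereocentre C7 is not controlled here and forms as both epimers, while C10 is untouched; C7 is fixed in step 11. The step needs migration of C8 in preference to C5: C5 is neopentylic to the quaternary C10, so the rotamer that places it anti to N2 presses the isopropyl group against the C10 substituents, whereas C8 is an unhindered methylene. Because C4 is still an alkene, the ring carbonyl is the only electrophile for the diazoalkane, and the α-branched product is too hindered to be homologated a second time.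

Step 8
Reactants: 15 (5R)-2-isopropyl-5-methyl-5-[4-(4-methoxybenzyloxymethyl)pent-4-enyl]cyclohexanone (both C7 epimers)
Product: 16 (5R)-2-isopropyl-5-methyl-5-[5-(4-methoxybenzyloxy)-4-oxopentyl]cyclohexanone (both C7 epimers)
Conditions: OsO4 (cat.), NaIO4, 2,6-lutidine, dioxane/H2O, rt
Reagents that add atoms: sodium periodate, [Na+].[O-]I(=O)(=O)=O
Why: Lemieux–Johnson cleavage of the only alkene unmasks the C4 ketone with loss of the methylene carbon, 2,6-lutidine suppressing over-oxidation.

Step 9
Reactants: 16 (5R)-2-isopropyl-5-methyl-5-[5-(4-methoxybenzyloxy)-4-oxopentyl]cyclohexanone (both C7 epimers)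
Product: 17 4β-hydroxy-15-(4-methoxybenzyloxy)-5αH-eudesman-6-one (both C7 epimers)
Conditions: NaOMe (cat.), MeOH, 0 °C → rt
Reagents that add atoms: none
Why: Reversible intramolecular aldol addition of the C5 enolate to the activated α-alkoxy C4 ketone is the only closure to an unstrained fused six-membered ring, and under equilibrium control the fusion should become trans (C5) with the larger CH2O group equatorial, i.e. 4β-OH, which does not matter because C4 is re-set in steps 15 and 16.

Step 10
Reactants: 17 4β-hydroxy-15-(4-methoxybenzyloxy)-5αH-eudesman-6-one (both C7 epimers)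
Product: 18 4β,15-[(4-methoxybenzylidene)dioxy]-5αH-eudesman-6-one (both C7 epimers; both acetal epimers)
Conditions: DDQ, 4 Å molecular sieves, CH2Cl2, 0 °C
Reagents that add atoms: none
Why: DDQ oxidises the 4-methoxybenzyl ether to an oxocarbenium ion that the neighbouring tertiary hydroxyl traps (oxidative acetalisation), which ties up O4 and O15 and blocks retro-aldol cleavage in the next step.

Step 11
Reactants: 18 4β,15-[(4-methoxybenzylidene)dioxy]-5αH-eudesman-6-one (both C7 epimers; both acetal epimers)
Product: 20 4β,15-[(4-methoxybenzylidene)dioxy]-5αH,7αH-eudesman-6β-ol, via 7β-isopropyl ketone 19 (not isolated)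
Conditions: NaOMe, MeOH/THF, rt; then NaBH4, 0 °C → rt
Reagents that add atoms: none
Why: Dynamic kinetic reduction, in which methoxide interconverts the C7 epimers through the C6–C7 enolate while borohydride can reach C6 only from the α face (the β face is blocked by the axial C10 methyl and the axial O4), and since an axial 7α-isopropyl group shields that face the 7β-epimer is drained to the 6β-alcohol with equatorial isopropyl.

Step 12
Reactants: 20 4β,15-[(4-methoxybenzylidene)dioxy]-5αH,7αH-eudesman-6β-ol; 21 (diethoxyphosphoryl)acetic acid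
Product: 22 4β,15-[(4-methoxybenzylidene)dioxy]-5αH,7αH-eudesman-6β-yl (diethoxyphosphoryl)acetate
Conditions: 21, N,N'-dicyclohexylcarbodiimide, 4-(dimethylamino)pyridine (cat.), CH2Cl2, 0 °C → rt
Reagents that add atoms: none
Why: Steglich-type esterification, in which the carbodiimide turns 21 into a small ketene-like acylating species that should reach the hindered axial 6β-hydroxyl.

Step 13
Reactants: 22 4β,15-[(4-methoxybenzylidene)dioxy]-5αH,7αH-eudesman-6β-yl (diethoxyphosphoryl)acetate
Product: 23 4β,15-dihydroxy-5αH,7αH-eudesman-6β-yl (diethoxyphosphoryl)acetate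
Conditions: AcOH/THF/H2O, 40 °C
Reagents that add atoms: none
Why: Mild acid hydrolysis of the 4-methoxybenzylidene acetal, under which the ester is stable and acyl transfer to the tertiary O4 is unfavourable.

Step 14
Reactants: 23 4β,15-dihydroxy-5αH,7αH-eudesman-6β-yl (diethoxyphosphoryl)acetate
Product: 24 4β,15-(thiocarbonyldioxy)-5αH,7αH-eudesman-6β-yl (diethoxyphosphoryl)acetate
Conditions: 1,1'-thiocarbonyldiimidazole, 4-(dimethylamino)pyridine, toluene, 90 °C
Reagents that add atoms: 1,1'-thiocarbonyldiimidazole, S=C(n1ccnc1)n1ccnc1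
Why: The primary 15-OH is thioacylated first and the adjacent tertiary 4-OH then closes the five-membered cyclic thionocarbonate, the first stage of a Corey–Winter olefination.

Step 15
Reactants: 24 4β,15-(thiocarbonyldioxy)-5αH,7αH-eudesman-6β-yl (diethoxyphosphoryl)acetate
Product: 25 5αH,7αH-eudesm-4(15)-en-6β-yl (diethoxyphosphoryl)acetate
Conditions: 1,3-dimethyl-2-phenyl-1,3,2-diazaphospholidine, THF, 40 °C
Reagents that add atoms: none
Why: Corey–Winter olefination in its mild Corey–Hopkins form removes sulfur and CO2 to give the exocyclic 4(15)-alkene from either C4 epimer under neutral conditions that leave C5–H undisturbed.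

Step 16
Reactants: 25 5αH,7αH-eudesm-4(15)-en-6β-yl (diethoxyphosphoryl)acetate
Product: 26 4α,15-dihydroxy-5αH,7αH-eudesman-6β-yl (diethoxyphosphoryl)acetate
Conditions: OsO4 (5 mol%), N-methylmorpholine N-oxide, acetone/H2O, rt
Reagents that add atoms: N-methylmorpholine N-oxide, C[N+]1([O-])CCOCC1; water, O
Why: Upjohn dihydroxylation, in which OsO4 should add to the exocyclic alkene from the α face because the β face is screened by the axial C10 methyl and the 6β-ester, placing 4-OH α (equatorial) and C15 β (axial) as in the target.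

Step 17
Reactants: 26 4α,15-dihydroxy-5αH,7αH-eudesman-6β-yl (diethoxyphosphoryl)acetate; 27 benzaldehyde
Product: 28 4α,15-dihydroxy-5αH,7αH-eudesman-6β-yl (E)-cinnamate (CNP0198850.1)
Conditions: 27, LiCl, iPr2NEt, MeCN, rt
Reagents that add atoms: none
Why: Horner–Wadsworth–Emmons olefination under Masamune–Roush conditions should give the (E)-cinnamate under mild base that the free diol tolerates.

Compound list
1 | 2,3-dibromoprop-1-ene | C=C(Br)CBr | starting material
2 | (4-methoxyphenyl)methanol | COc1ccc(CO)cc1 | starting material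
3 | 2-bromoallyl 4-methoxybenzyl ether | C=C(Br)COCc1ccc(OC)cc1 | intermediate
4 | allyl tert-butyldimethylsilyl ether | C=CCO[Si](C)(C)C(C)(C)C | starting material
5 | 9-[3-(tert-butyldimethylsilyloxy)propyl]-9-borabicyclo[3.3.1]nonane | CC(C)(C)[Si](C)(C)OCCCB1C2CCCC1CCC2 | intermediate
6 | tert-butyldimethylsilyl ether of 4-[(4-methoxybenzyloxy)methyl]pent-4-en-1-ol | C=C(CCCO[Si](C)(C)C(C)(C)C)COCc1ccc(OC)cc1 | intermediate
7 | 4-[(4-methoxybenzyloxy)methyl]pent-4-en-1-ol | C=C(CCCO)COCc1ccc(OC)cc1 | intermediate
8 | 5-bromo-2-[(4-methoxybenzyloxy)methyl]pent-1-ene | C=C(CCCBr)COCc1ccc(OC)cc1 | intermediate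
9 | 3-methylcyclopent-2-en-1-one | CC1=CC(=O)CC1 | starting material
10 | {4-[(4-methoxybenzyloxy)methyl]pent-4-enyl}magnesium bromide | C=C(CCC[Mg]Br)COCc1ccc(OC)cc1 | intermediate
11 | (R)-3-methyl-3-[4-(4-methoxybenzyloxymethyl)pent-4-enyl]cyclopentanone | O=C1C[C@](C)(CCCC(=C)COCc2ccc(OC)cc2)CC1 | intermediate
12 | 2-methylpropanal | CC(C)C=O | starting material
13 | (2-methylpropylidene)hydrazine | CC(C)C=NN | intermediate
14 | 2-methyl-1-diazopropane | CC(C)C=[N+]=[N-] | intermediate
15 | (5R)-2-isopropyl-5-methyl-5-[4-(4-methoxybenzyloxymethyl)pent-4-enyl]cyclohexanone, both epimers at the isopropyl-bearing carbon (C7) | CC(C)C1CC[C@@](C)(CCCC(=C)COCc2ccc(OC)cc2)CC1=O | intermediate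
16 | (5R)-2-isopropyl-5-methyl-5-[5-(4-methoxybenzyloxy)-4-oxopentyl]cyclohexanone, both C7 epimers | CC(C)C1CC[C@@](C)(CCCC(=O)COCc2ccc(OC)cc2)CC1=O | intermediate
17 | 4β-hydroxy-15-(4-methoxybenzyloxy)-5αH-eudesman-6-one, trans-fused, 10β-methyl, both C7 epimers | CC(C)C1CC[C@@]2(C)CCC[C@@](O)(COCc3ccc(OC)cc3)[C@@H]2C1=O | intermediate
18 | 4β,15-[(4-methoxybenzylidene)dioxy]-5αH-eudesman-6-one, both C7 epimers, both acetal epimers | CC(C)C1CC[C@@]2(C)CCC[C@@]3(COC(c4ccc(OC)cc4)O3)[C@@H]2C1=O | intermediate
19 | 4β,15-[(4-methoxybenzylidene)dioxy]-5αH,7αH-eudesman-6-one (7β-isopropyl), both acetal epimers | CC(C)[C@@H]1CC[C@@]2(C)CCC[C@@]3(COC(c4ccc(OC)cc4)O3)[C@@H]2C1=O | intermediate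
20 | 4β,15-[(4-methoxybenzylidene)dioxy]-5αH,7αH-eudesman-6β-ol, both acetal epimers | CC(C)[C@@H]1CC[C@@]2(C)CCC[C@@]3(COC(c4ccc(OC)cc4)O3)[C@@H]2[C@@H]1O | intermediate
21 | (diethoxyphosphoryl)acetic acid | OC(=O)CP(=O)(OCC)OCC | starting material
22 | 4β,15-[(4-methoxybenzylidene)dioxy]-5αH,7αH-eudesman-6β-yl (diethoxyphosphoryl)acetate, both acetal epimers | CC(C)[C@@H]1CC[C@@]2(C)CCC[C@@]3(COC(c4ccc(OC)cc4)O3)[C@@H]2[C@@H]1OC(=O)CP(=O)(OCC)OCC | intermediate
23 | 4β,15-dihydroxy-5αH,7αH-eudesman-6β-yl (diethoxyphosphoryl)acetate | CC(C)[C@@H]1CC[C@@]2(C)CCC[C@@](O)(CO)[C@@H]2[C@@H]1OC(=O)CP(=O)(OCC)OCC | intermediate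
24 | 4β,15-(thiocarbonyldioxy)-5αH,7αH-eudesman-6β-yl (diethoxyphosphoryl)acetate | CC(C)[C@@H]1CC[C@@]2(C)CCC[C@@]3(COC(=S)O3)[C@@H]2[C@@H]1OC(=O)CP(=O)(OCC)OCC | intermediate
25 | 5αH,7αH-eudesm-4(15)-en-6β-yl (diethoxyphosphoryl)acetate | CC(C)[C@@H]1CC[C@@]2(C)CCCC(=C)[C@@H]2[C@@H]1OC(=O)CP(=O)(OCC)OCC | intermediate
26 | 4α,15-dihydroxy-5αH,7αH-eudesman-6β-yl (diethoxyphosphoryl)acetate | CC(C)[C@@H]1CC[C@@]2(C)CCC[C@](O)(CO)[C@@H]2[C@@H]1OC(=O)CP(=O)(OCC)OCC | intermediate
27 | benzaldehyde | O=Cc1ccccc1 | starting material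
28 | 4α,15-dihydroxy-5αH,7αH-eudesman-6β-yl (E)-3-phenylprop-2-enoate | CC(C)[C@@H]1CC[C@@]2(C)CCC[C@](O)(CO)[C@@H]2[C@@H]1OC(=O)/C=C/c1ccccc1 | target

Total step count: 17. Longest linear sequence: 16 steps (steps 1–5 and 7–17, from 2,3-dibromoprop-1-ene).

Steps most likely to fail

Step 7. The 1,2-shift may lose regiocontrol (migration of C5 instead of C8), or the non-stabilised diazoalkane may decompose before it adds to the ketone. The fallback sets out from bromide 8. Its Grignard reagent 10 is added to 3-methylcyclohex-2-en-1-one under the Cu(OTf)2/carbene conditions of step 5 to give (R)-3-methyl-3-[4-(4-methoxybenzyloxymethyl)pent-4-enyl]cyclohexanone F1. Condensation with 1,1-dimethylhydrazine gives the dimethylhydrazone F2. LDA deprotonates the unhindered C7 methylene, and 2-iodopropane alkylates the azaenolate to the isopropyl hydrazone F3. Hydrolysis with aqueous oxalic acid brings the route back at 15.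

Step 11. Interconversion of the C7 epimers may be slower than reduction, or methoxide may cause β-elimination of the C4 acetal oxygen through the C5 enolate. The fallback sets out from 18. Dehydrogenation with 2-iodoxybenzoic acid (DMSO, 65 °C) can occur only on the C7–C8 side and gives the 7-en-6-one F4. Hydrogenation (H2, Pd/C, EtOAc) delivers hydrogen to the α face opposite the C10 methyl and gives 19. NaBH4 in MeOH without added base then reduces 19, and the route is rejoined at 20.

Step 5. Enantioselectivity may erode through background addition of the Grignard reagent to the five-membered enone. The fallback sets out from 10 (made from 8). 1,2-Addition to 3-ethoxycyclopent-2-en-1-one and acidic work-up give 3-[4-(4-methoxybenzyloxymethyl)pent-4-enyl]cyclopent-2-en-1-one F5. Copper-catalysed asymmetric conjugate addition of Me3Al (Cu(OTf)2, chiral carbene or phosphoramidite ligand) then installs the methyl group and brings the route back at 11.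

Further compounds
F1 | step 7 | (R)-3-methyl-3-[4-(4-methoxybenzyloxymethyl)pent-4-enyl]cyclohexanone | O=C1C[C@](C)(CCCC(=C)COCc2ccc(OC)cc2)CCC1
F2 | step 7 | N,N-dimethylhydrazone of F1 | CN(C)N=C1C[C@](C)(CCCC(=C)COCc2ccc(OC)cc2)CCC1
F3 | step 7 | N,N-dimethylhydrazone of 15 | CN(C)N=C1C[C@](C)(CCCC(=C)COCc2ccc(OC)cc2)CCC1C(C)C
F4 | step 11 | 4β,15-[(4-methoxybenzylidene)dioxy]-5αH-eudesm-7-en-6-one | CC(C)C1=CC[C@@]2(C)CCC[C@@]3(COC(c4ccc(OC)cc4)O3)[C@@H]2C1=O
F5 | step 5 | 3-[4-(4-methoxybenzyloxymethyl)pent-4-enyl]cyclopent-2-en-1-one | O=C1C=C(CCCC(=C)COCc2ccc(OC)cc2)CC1
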